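**Retrosynthetic overview**

- The target is two identical 8-acyl-2,2-dimethylchroman-5,7-diols joined at C6 and C6' through the CH of a 6-methylheptane-1,1-diyl bridge. The two (R)-2-methylbutanoyl groups at C8 and C8' are removed last (C8–acyl bond, ortho-acylation), after the O5 silyl ethers.
- Feature used: in each benzene ring (C4a, C5, C6, C7, C8, C8a) oxygen sits on C5, C7 and C8a and carbon on C4a, C6 and C8, and O1–C8a and C4–C4a are already tied together by the pyran ring (O1, C2, C3, C4).
- Key disconnection, made twice: C6–C7 and C4a–C5. C7, C8, C8a and C4a with the complete pyran ring come from a pyran-fused 3-alkoxycyclobutenone; C5, C6 and the bridge carbon come from a bis(siloxyalkyne).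
- Cyclobutenone: ketene/ethoxyacetylene [2+2], hydrolysis to the 2-prenyl-1,3-dione enol, acid cyclisation. Diyne: ester plus two HC≡CMgBr, Nicholas deoxygenation, acetylide oxidation and O-silylation.
- Ring order: cyclobutenone ring, then the pyran ring, then both benzene rings together in the key step.

Key step: step 10

Remark on the chemistry: 5 is formed racemic and 18 as a mixture of diastereomers at its two spiro carbons; these centres are destroyed later. The bridge carbon of 19, 22 and 23 carries two identical aryl groups and is not a stereocentre, so the only stereocentres of the target are the two (R) centres brought in with 20.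

**Route**

Step 1
Reactants: 1 5-methylhex-4-enoic acid
Product: 2 5-methylhex-4-enoyl chloride
Conditions: (COCl)2, DMF (cat.), CH2Cl2, 0 → 20 °C
Reagents that add atoms: oxalyl chloride, ClC(=O)C(=O)Cl
Why: Vilsmeier-type activation of the acid gives the acid chloride under base-free, gas-evolving conditions that should leave the trisubstituted alkene untouched.

Step 2
Reactants: 2 5-methylhex-4-enoyl chloride; 3 ethoxyacetylene
Product: 5 rac-3-ethoxy-4-(3-methylbut-2-en-1-yl)cyclobut-2-en-1-one, via 5-methylhexa-1,4-dien-1-one 4 (not isolated)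
Conditions: Et3N, 3 (3 equiv), Et2O, 0 → 20 °C, slow addition of 2
Reagents that add atoms: none
Why: Dehydrochlorination gives the aldoketene, which is trapped by excess ynol ether in a ketene–alkoxyalkyne [2+2] cycloaddition (the CH terminus of the alkyne bonds to the ketene carbonyl carbon); the C4 stereocentre forms racemic and is erased in step 3.

Step 3
Reactants: 5 rac-3-ethoxy-4-(3-methylbut-2-en-1-yl)cyclobut-2-en-1-one
Product: 6 3-hydroxy-2-(3-methylbut-2-en-1-yl)cyclobut-2-en-1-one
Conditions: 2 M HCl, THF, 0 → 20 °C
Reagents that add atoms: water, O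
Why: Acid hydrolysis of the vinylogous ester gives the 2-substituted cyclobutane-1,3-dione, which should rest as the enol whose double bond carries the prenyl group; cold dilute acid should spare the alkene and the strained ring, and 6 is taken on without storage.

Step 4
Reactants: 6 3-hydroxy-2-(3-methylbut-2-en-1-yl)cyclobut-2-en-1-one
Product: 7 3,3-dimethyl-2-oxabicyclo[4.2.0]oct-1(6)-en-7-one
Conditions: Amberlyst-15 (sulfonic acid resin), CH2Cl2, 20 °C
Reagents that add atoms: none
Why: Brønsted-acid hydroalkoxylation, in which Markovnikov protonation of the prenyl alkene gives a tertiary cation that the enol oxygen captures in a six-membered ring closure, as in the cyclisation of 2-prenyl-1,3-diones to 2,2-dimethyldihydropyrans; the ring-fusion enol ether is the expected thermodynamic isomer.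

Step 5
Reactants: 8 methyl 6-methylheptanoate
Product: 10 3-(5-methylhexyl)penta-1,4-diyn-3-ol, via 8-methylnon-1-yn-3-one 9 (not isolated)
Conditions: HC≡CMgBr (2.5 equiv), THF, 0 → 20 °C; aq NH4Cl
Reagents that add atoms: ethynylmagnesium bromide, C#C[Mg]Br
Why: Double Grignard addition to an ester, in which the ynone formed after loss of methoxide is more electrophilic than the ester and takes up the second alkynyl group to give the tertiary diethynyl carbinol.

Step 6
Reactants: 10 3-(5-methylhexyl)penta-1,4-diyn-3-ol
Product: 11 [3-(5-methylhexyl)penta-1,4-diyn-3-ol]bis(hexacarbonyldicobalt)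
Conditions: Co2(CO)8 (2.2 equiv), CH2Cl2, 20 °C
Reagents that add atoms: Co2(CO)8, O=C=[Co](=C=O)(=C=O)(=C=O)[Co](=C=O)(=C=O)(=C=O)=C=O
Why: Each terminal alkyne displaces two CO ligands to form a stable alkyne–Co2(CO)6 complex, which makes the carbinol carbon a latent Nicholas cation.

Step 7
Reactants: 11 [3-(5-methylhexyl)penta-1,4-diyn-3-ol]bis(hexacarbonyldicobalt)
Product: 12 [3-(5-methylhexyl)penta-1,4-diyne]bis(hexacarbonyldicobalt)
Conditions: Et3SiH, CF3CO2H, CH2Cl2, 0 °C
Reagents that add atoms: none
Why: Nicholas reduction (ionic hydrogenation), in which acid ionises the tertiary alcohol to a cobalt-stabilised propargylic cation that can take hydride only at the former carbinol carbon, so no allene can form, and any enyne complex formed by proton loss is re-protonated to the same cation.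

Step 8
Reactants: 12 [3-(5-methylhexyl)penta-1,4-diyne]bis(hexacarbonyldicobalt)
Product: 13 3-(5-methylhexyl)penta-1,4-diyne
Conditions: (NH4)2Ce(NO3)6, acetone, −78 → 0 °C
Reagents that add atoms: none
Why: Oxidative decomplexation, in which tetravalent cerium oxidises the zerovalent cobalt of both clusters to divalent cobalt and frees the alkynes without base, so the skipped diyne should not isomerise.

Step 9
Reactants: 13 3-(5-methylhexyl)penta-1,4-diyne
Product: 16 3-(5-methylhexyl)-1,5-bis(triisopropylsilyloxy)penta-1,4-diyne, via dilithium diacetylide 14 (not isolated), via dilithium bis-ynolate 15 (not isolated)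
Conditions: n-BuLi (2.0 equiv), THF, −78 °C; t-BuOOLi (from t-BuOOH, LiN(SiMe3)2), −78 → 0 °C; i-Pr3SiOTf, −78 → 0 °C
Reagents that add atoms: tert-butyl hydroperoxide, CC(C)(C)OO; triisopropylsilyl trifluoromethanesulfonate, CC(C)[Si](OS(=O)(=O)C(F)(F)F)(C(C)C)C(C)C
Why: Electrophilic oxygen transfer from a lithium alkyl peroxide to each lithium acetylide gives the ynolate, which the bulky silyl triflate traps on oxygen; with both termini lithiated first, removal of the bridge C–H is disfavoured, so prototropic isomerisation should be held back.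

Step 10
Reactants: 7 3,3-dimethyl-2-oxabicyclo[4.2.0]oct-1(6)-en-7-one (2.5 equiv); 16 3-(5-methylhexyl)-1,5-bis(triisopropylsilyloxy)penta-1,4-diyne
Product: 19 6,6'-(6-methylheptane-1,1-diyl)bis[2,2-dimethyl-5-(triisopropylsilyloxy)chroman-7-ol], via vinylketene 17 (not isolated), via bis(4-vinylcyclobutenone) 18 (not isolated)
Conditions: hν (254 nm), degassed ClCH2CH2Cl, 20 °C; then 80 °C in the dark
Reagents that add atoms: none
Why: Light opens each molecule of 7 by 4π electrocyclic ring opening to vinylketene 17, whose ketene carbon bonds to the bridge-bearing alkyne carbon and whose α-carbon bonds to the siloxy carbon in a [2+2] cycloaddition (C6–C7 and C4a–C5), giving the spiro 4-vinylcyclobutenones 18; warming opens these by a second 4π ring opening to dienylketenes. Each benzene ring is then closed by thermal 6π electrocyclisation of the dienylketene (C7–C8 bond) and tautomerisation of the cyclohexadienone to the phenol. The closest known reaction type is the Danheiser benzannulation of cyclobutenones with siloxyalkynes to resorcinol monosilyl ethers, here run on both arms of a diyne with a pyran-fused 3-alkoxycyclobutenone, a combination that is untested. No stereocentre is formed in the product, and the spiro centres of 18 are lost on aromatisation. The step needs the regiochemistry of the ketene–alkyne addition, which is fixed by the polarisation of the ynol ether (its carbon β to oxygen is the nucleophile and attacks the ketene carbonyl carbon), so that the bridge ends at C6 between the C7 hydroxyl and the C5 silyl ether with C8 as the only ring C–H. It also needs both arms to react before the first-formed phenol can add to the remaining siloxyalkyne, which excess 7 and neutral photochemical initiation at 20 °C should favour.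

Step 11
Reactants: 20 (R)-2-methylbutanoic acid
Product: 21 (R)-2-methylbutanoyl chloride
Conditions: (COCl)2, DMF (cat.), CH2Cl2, 0 → 20 °C
Reagents that add atoms: oxalyl chloride, ClC(=O)C(=O)Cl
Why: Acid chloride formation without base avoids ketene formation and enolisation, so the (R) α-stereocentre of the starting acid should be kept.

Step 12
Reactants: 19 6,6'-(6-methylheptane-1,1-diyl)bis[2,2-dimethyl-5-(triisopropylsilyloxy)chroman-7-ol]; 21 (R)-2-methylbutanoyl chloride (2.4 equiv)
Product: 22 6,6'-(6-methylheptane-1,1-diyl)bis{8-[(2R)-2-methylbutanoyl]-2,2-dimethyl-5-(triisopropylsilyloxy)chroman-7-ol}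
Conditions: TiCl4, CH2Cl2, −40 → 0 °C
Reagents that add atoms: none
Why: Titanium-phenoxide-directed Friedel–Crafts ortho-acylation, in which C8 is the only unsubstituted ring carbon and is activated by the ortho C7 hydroxyl, the ortho ring oxygen and the para silyloxy group, so each ring should be acylated once at low temperature, where the acyl α-stereocentre should not enolise.

Step 13
Reactants: 22 6,6'-(6-methylheptane-1,1-diyl)bis{8-[(2R)-2-methylbutanoyl]-2,2-dimethyl-5-(triisopropylsilyloxy)chroman-7-ol}
Product: 23 6,6'-(6-methylheptane-1,1-diyl)bis{8-[(2R)-2-methylbutanoyl]-2,2-dimethylchroman-5,7-diol} (CNP0324275.1)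
Conditions: Bu4NF, AcOH, THF, 0 → 20 °C
Reagents that add atoms: none
Why: Fluoride cleaves both aryl silyl ethers (strong Si–F bond, phenoxide leaving group), and the acetic acid buffer should keep the ketone α-stereocentres from epimerising and the doubly benzylic bridge from base-induced scrambling.

**Compound list**

1 | 5-methylhex-4-enoic acid | CC(C)=CCCC(=O)O | starting material
2 | 5-methylhex-4-enoyl chloride | CC(C)=CCCC(=O)Cl | intermediate
3 | ethoxyacetylene | CCOC#C | starting material
4 | 5-methylhexa-1,4-dien-1-one (the ketene from 2) | CC(C)=CCC=C=O | intermediate (not isolated)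
5 | rac-3-ethoxy-4-(3-methylbut-2-en-1-yl)cyclobut-2-en-1-one | CCOC1=CC(=O)C1CC=C(C)C | intermediate
6 | 3-hydroxy-2-(3-methylbut-2-en-1-yl)cyclobut-2-en-1-one | CC(C)=CCC1=C(O)CC1=O | intermediate
7 | 3,3-dimethyl-2-oxabicyclo[4.2.0]oct-1(6)-en-7-one | O=C1CC2=C1CCC(C)(C)O2 | intermediate
8 | methyl 6-methylheptanoate | COC(=O)CCCCC(C)C | starting material
9 | 8-methylnon-1-yn-3-one | C#CC(=O)CCCCC(C)C | intermediate (not isolated)
10 | 3-(5-methylhexyl)penta-1,4-diyn-3-ol | C#CC(O)(C#C)CCCCC(C)C | intermediate
11 | [3-(5-methylhexyl)penta-1,4-diyn-3-ol]bis(hexacarbonyldicobalt), each C≡C bridging one Co2(CO)6 unit | [CH]12[Co]3(=C=O)(=C=O)(=C=O)[Co]1(=C=O)(=C=O)(=C=O)C23C(O)(CCCCC(C)C)C12[CH]3[Co]1(=C=O)(=C=O)(=C=O)[Co]23(=C=O)(=C=O)(=C=O) | intermediate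
12 | [3-(5-methylhexyl)penta-1,4-diyne]bis(hexacarbonyldicobalt) | [CH]12[Co]3(=C=O)(=C=O)(=C=O)[Co]1(=C=O)(=C=O)(=C=O)C23C(CCCCC(C)C)C12[CH]3[Co]1(=C=O)(=C=O)(=C=O)[Co]23(=C=O)(=C=O)(=C=O) | intermediate
13 | 3-(5-methylhexyl)penta-1,4-diyne | C#CC(C#C)CCCCC(C)C | intermediate
14 | dilithium 3-(5-methylhexyl)penta-1,4-diyne-1,5-diide | [Li]C#CC(CCCCC(C)C)C#C[Li] | intermediate (not isolated)
15 | dilithium 3-(5-methylhexyl)penta-1,4-diyne-1,5-bis(olate) | [Li]OC#CC(CCCCC(C)C)C#CO[Li] | intermediate (not isolated)
16 | 3-(5-methylhexyl)-1,5-bis(triisopropylsilyloxy)penta-1,4-diyne | CC(C)CCCCC(C#CO[Si](C(C)C)(C(C)C)C(C)C)C#CO[Si](C(C)C)(C(C)C)C(C)C | intermediate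
17 | (6,6-dimethyl-2-methylideneoxan-3-ylidene)methanone (vinylketene from 7) | O=C=C1CCC(C)(C)OC1=C | intermediate (not isolated)
18 | 2,2'-(6-methylheptane-1,1-diyl)bis[7,7-dimethyl-5-methylidene-3-(triisopropylsilyloxy)-6-oxaspiro[3.5]non-2-en-1-one], mixture of diastereomers | CC(C)CCCCC(C1=C(O[Si](C(C)C)(C(C)C)C(C)C)C2(CCC(C)(C)OC2=C)C1=O)C1=C(O[Si](C(C)C)(C(C)C)C(C)C)C2(CCC(C)(C)OC2=C)C1=O | intermediate (not isolated)
19 | 6,6'-(6-methylheptane-1,1-diyl)bis[2,2-dimethyl-5-(triisopropylsilyloxy)chroman-7-ol] | CC(C)CCCCC(c1c(O)cc2OC(C)(C)CCc2c1O[Si](C(C)C)(C(C)C)C(C)C)c1c(O)cc2OC(C)(C)CCc2c1O[Si](C(C)C)(C(C)C)C(C)C | intermediate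
20 | (R)-2-methylbutanoic acid | CC[C@@H](C)C(=O)O | starting material
21 | (R)-2-methylbutanoyl chloride | CC[C@@H](C)C(=O)Cl | intermediate
22 | 6,6'-(6-methylheptane-1,1-diyl)bis{8-[(2R)-2-methylbutanoyl]-2,2-dimethyl-5-(triisopropylsilyloxy)chroman-7-ol} | CC[C@@H](C)C(=O)c1c(O)c(C(CCCCC(C)C)c2c(O[Si](C(C)C)(C(C)C)C(C)C)c3c(c(C(=O)[C@H](C)CC)c2O)OC(C)(C)CC3)c(O[Si](C(C)C)(C(C)C)C(C)C)c2c1OC(C)(C)CC2 | intermediate
23 | 6,6'-(6-methylheptane-1,1-diyl)bis{8-[(2R)-2-methylbutanoyl]-2,2-dimethylchroman-5,7-diol} | CC[C@@H](C)C(=O)c1c(O)c(C(CCCCC(C)C)c2c(O)c3c(c(C(=O)[C@H](C)CC)c2O)OC(C)(C)CC3)c(O)c2c1OC(C)(C)CC2 | target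

**Step count**

Total steps: 13. Longest linear sequence: 8 steps (8 → 10 → 11 → 12 → 13 → 16 → 19 → 22 → 23; steps 5, 6, 7, 8, 9, 10, 12, 13).

**Steps most likely to fail**

1. Step 10. The first-formed C7 hydroxyl may add across the neighbouring siloxyalkyne arm before the second benzannulation. The second arm may also stall beside the crowded ortho silyloxy group, or ring opening of the 3-alkoxycyclobutenone may be slow enough for photodegradation to compete. Fallback: the bridge would be made last by the classical aldehyde condensation of acylphloroglucinols instead of by benzannulation. Acid chloride 21 would acylate phloroglucinol (Oc1cc(O)cc(O)c1; AlCl3, CH2Cl2/PhNO2, 0 → 20 °C) to (2R)-2-methyl-1-(2,4,6-trihydroxyphenyl)butan-1-one F1. Acid-mediated chroman annulation with 2-methylbut-3-en-2-ol (BF3·OEt2, dioxane, 20 °C) would give (2R)-1-(5,7-dihydroxy-2,2-dimethylchroman-8-yl)-2-methylbutan-1-one F2 after separation from its 6-acyl isomer. Ester 8 would be reduced with i-Bu2AlH (CH2Cl2, −78 °C) to 6-methylheptanal F3. Two equivalents of F2 would then be condensed with F3 under mild acid or amine catalysis (Knoevenagel condensation to an ortho-quinone methide, then conjugate addition of the second chroman through its free C6). This fallback sets out from 21 and 8 and comes back to the route at 23.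

2. Step 12. The Lewis acid and the HCl set free may cleave or scramble the electron-rich diarylmethine bridge, O-acylation may fail to migrate to C8, or enolisation of the activated acyl group may erode the (R) configuration. Fallback: the acyl group would be brought in through an aryllithium instead of an acylium ion. Both C7 hydroxyls of 19 would be protected (MOMCl, i-Pr2NEt, CH2Cl2) to give 6,6'-(6-methylheptane-1,1-diyl)bis[7-(methoxymethoxy)-2,2-dimethyl-5-(triisopropylsilyloxy)chroman] F4. Directed ortho-lithiation at C8, between the methoxymethoxy group and the ring oxygen (n-BuLi, TMEDA, THF, −78 → 0 °C), followed by the Weinreb amide (2R)-N-methoxy-N,2-dimethylbutanamide F5 (from 21 with MeNHOMe·HCl and pyridine) should give the 8,8'-bis[(2R)-2-methylbutanoyl] bis(methoxymethyl) ether F6. The ketone is released only on work-up, so the α-centre is not exposed to base as a ketone. HCl in MeOH at 20 °C would remove the methoxymethyl groups. This fallback sets out from 19 and comes back at 22.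

3. Step 4. Acid-promoted ring cleavage or oligomerisation of the strained hydroxycyclobutenone may outrun hydroalkoxylation of the alkene. Fallback: the O–C bond would be formed by electrophile-induced cyclisation under buffered conditions instead of by protonation. Treatment of 6 with I2 and NaHCO3 (MeCN, 0 °C) should give, by 6-endo iodoetherification at the tertiary carbon, rac-4-iodo-3,3-dimethyl-2-oxabicyclo[4.2.0]oct-1(6)-en-7-one F7. Radical deiodination (Bu3SnH, Et3B, air, toluene, 20 °C) would then deliver 7. This fallback sets out from 6 and comes back at 7.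

**Further compounds**

F1 | step 10 | (2R)-2-methyl-1-(2,4,6-trihydroxyphenyl)butan-1-one | CC[C@@H](C)C(=O)c1c(O)cc(O)cc1O
F2 | step 10 | (2R)-1-(5,7-dihydroxy-2,2-dimethylchroman-8-yl)-2-methylbutan-1-one | CC[C@@H](C)C(=O)c1c(O)cc(O)c2c1OC(C)(C)CC2
F3 | step 10 | 6-methylheptanal | CC(C)CCCCC=O
F4 | step 12 | 6,6'-(6-methylheptane-1,1-diyl)bis[7-(methoxymethoxy)-2,2-dimethyl-5-(triisopropylsilyloxy)chroman] | CC(C)CCCCC(c1c(OCOC)cc2OC(C)(C)CCc2c1O[Si](C(C)C)(C(C)C)C(C)C)c1c(OCOC)cc2OC(C)(C)CCc2c1O[Si](C(C)C)(C(C)C)C(C)C
F5 | step 12 | (2R)-N-methoxy-N,2-dimethylbutanamide | CC[C@@H](C)C(=O)N(C)OC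
F6 | step 12 | 6,6'-(6-methylheptane-1,1-diyl)bis{7-(methoxymethoxy)-8-[(2R)-2-methylbutanoyl]-2,2-dimethyl-5-(triisopropylsilyloxy)chroman} | CC[C@@H](C)C(=O)c1c(OCOC)c(C(CCCCC(C)C)c2c(O[Si](C(C)C)(C(C)C)C(C)C)c3c(c(C(=O)[C@H](C)CC)c2OCOC)OC(C)(C)CC3)c(O[Si](C(C)C)(C(C)C)C(C)C)c2c1OC(C)(C)CC2
F7 | step 4 | rac-4-iodo-3,3-dimethyl-2-oxabicyclo[4.2.0]oct-1(6)-en-7-one | O=C1CC2=C1CC(I)C(C)(C)O2
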